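- A factor of 2.91 in the reagent E, from the west run to the south-west run, moves the ratio of Z (formed on the way) to the substrate X at 8.00 h from 0.391 to 0.413, a change far smaller. So I take the step from X to Z to run on the catalyst J; both runs hold J at 16 µM, and that its pace is first order in J is my assumption.

| flask | X | E | J | remark | time |
|---|---|---|---|---|---|
| west | 16 mM | 7.9 mM | 16 µM | run made earlier |  |
| south-west | 16 mM | 23 mM | 16 µM | run made earlier |  |
| Tuesday's | 16 mM | 30.0 mM | 16 µM |  | 15 h |
| Thursday's | 16 mM | 15.0 mM | 16 µM |  | 15 h |

| run | time / h | Q / % | L / % | Z / % | X / % |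
|---|---|---|---|---|---|
| west | 1.00 | 0 | 0 | 6 | 95 |
| west | 2.00 | 1 | 0 | 13 | 86 |
| west | 3.00 | 1 | 2 | 14 | 83 |
| west | 4.00 | 1 | 2 | 17 | 79 |
| west | 5.00 | 1 | 3 | 20 | 76 |
| west | 6.00 | 3 | 4 | 25 | 75 |
| west | 8.00 | 1 | 4 | 27 | 69 |
| south-west | 0.667 | 0 | 0 | 3 | 94 |
| south-west | 1.00 | 0 | 2 | 6 | 94 |
| south-west | 1.33 | 0 | 5 | 10 | 91 |
| south-west | 2.00 | 2 | 6 | 9 | 88 |
| south-west | 3.00 | 0 | 3 | 16 | 81 |
| south-west | 5.00 | 0 | 5 | 19 | 75 |
| south-west | 8.00 | 2 | 8 | 26 | 63 |

(readings scatter by 1.5 percentage points)



- which of these there is most of at the end, counted by the X in it, Tuesday's (Q / L / Z / X)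
- which of these there is most of at the end, counted by the X in it, Thursday's (Q / L / Z / X)
- how much there is at the end of the one of these that leads, in percent of the X charged: Tuesday's
- how much there is at the end of the one of these that leads, in percent of the X charged: Thursday's

- Fastest rung: averaged over both runs, X falls by 0.0650 /h of its charge early on, but by 0.0317 /h between 5.00 h and 8.00 h, slower. I read X and Z as nearing a balance, with a fading time τ (relaxation time), the time in which the net loss of X shrinks by a factor 2.72, of 7.65 h at this J, and I take τ to vary as one over J.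
- Next rung: the other product L reads 6.00% on average over the two runs at 8.00 h, so at that pace the charge of X takes about 133 h, far longer than τ.
- Slowest rung: the product Q reads less than L, at 1.50% on average at 8.00 h, against a scatter of 1.5 percentage points.
- My reckoning: 15 h is twice τ. Continuing the fading from the mean X at 8.00 h gives 54.1% for both Tuesday's and Thursday's, more than all else together, so X leads.
- The forecast also names X for Tuesday's and X for Thursday's, but lower than mine, at 37% and 43%; of Tuesday's it says: “X probably still leads, narrowly”.

The flask gives X in the lead, at 56.5% on Tuesday's and 60.3% on Thursday's, both above my 54.1%.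

    X + J ⇌ J + Z (K = 0.560, k = 68.0 /M/min)
    J + Z ⇌ D (K = 33.0 /M, k = 62.0 /M/min)
    E + D → J + Q (k = 39.0 /M/min)
    2 E → G (k = 0.0320 /M/min)
    X + E → L (k = 0.0110 /M/min)

The ratio of Z to X on Tuesday's stands at 0.486 at the end, after 1.96 τ. A neighbour flask, like Tuesday's but with 0.040 mM of J, has by my one-over-J rule τ = 3.06 h, so its 15 h is 4.90 τ, and its ratio of Z to X stands at 0.535.

The numbers in the tables were computed with constants of no real substance, noise included.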